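**Retrosynthetic overview**
1. The target comes from double ester reduction of a trans-(2S,3S)-2-syringyl-2,3-dihydrobenzofuran-3-carboxylate that carries a methyl propanoate side chain.
2. The key disconnection is the benzylic O1–C2 bond. Opening the dihydrofuran ring gives an achiral (E)-α-(2-hydroxyaryl)sinapate. In the forward direction, an organocatalytic enantioselective cycloisomerisation through its para-quinone methide tautomer sets C2 and C3 together.
3. The trisubstituted alkene comes from a Knoevenagel condensation of syringaldehyde with a 7-methoxybenzofuran-2(3H)-one, followed by methanolysis of the lactone.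
4. The aryl–CH2CO bond comes from ortho-hydroxyalkylation of methyl dihydroferulate with ethyl glyoxylate, then hydrogenolysis and lactonisation.
5. Ring order: both benzene rings are bought. A temporary lactone ring is made in step 2 and opened in step 3. The dihydrofuran ring is the only ring built for the target and is closed in step 4.

In step 4, whichever pseudo-enantiomeric squaramide delivers the (2S,3S) series is taken. The sense of induction of a new reaction cannot be predicted with certainty. The first run settles the choice.

**Route**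

Step 1
Reactants: 1 methyl 3-(4-hydroxy-3-methoxyphenyl)propanoate (methyl dihydroferulate); 2 ethyl glyoxylate (50% in toluene, freshly depolymerised)
Product: 3 ethyl 2-hydroxy-2-[2-hydroxy-3-methoxy-5-(3-methoxy-3-oxopropyl)phenyl]acetate (racemic)
Conditions: TiCl4 (1.1 equiv), CH2Cl2, −30 °C to rt, 6 h; aq. NH4Cl
Reagents that add atoms: none
Why: Ortho-specific Friedel–Crafts hydroxyalkylation: the TiCl4-bound phenol also binds the glyoxylate aldehyde and delivers it through a cyclic transition state to the only free ortho carbon, and the new carbinol centre is racemic and is erased in step 2.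

Step 2
Reactants: 3 ethyl 2-hydroxy-2-[2-hydroxy-3-methoxy-5-(3-methoxy-3-oxopropyl)phenyl]acetate
Product: 5 methyl 3-(7-methoxy-2-oxo-2,3-dihydro-1-benzofuran-5-yl)propanoate, via arylacetate 4 (not isolated)
Conditions: H2 (3 bar), 10% Pd/C, AcOH, H2SO4 (5 mol %), 60 °C; filter; TsOH·H2O (5 mol %), toluene, reflux with distillation of EtOH
Reagents that add atoms: none
Why: Acid-assisted benzylic hydrogenolysis (mandelate-to-arylacetate reduction) removes the carbinol oxygen, which the ortho-hydroxy ring activates, and the freed 2-hydroxyarylacetate then lactonises under acid catalysis as ethanol is distilled off; the racemic centre disappears, and the aliphatic ester and aryl ethers are inert to H2 over Pd/C.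

Step 3
Reactants: 5 methyl 3-(7-methoxy-2-oxo-2,3-dihydro-1-benzofuran-5-yl)propanoate; 6 syringaldehyde (4-hydroxy-3,5-dimethoxybenzaldehyde)
Product: 8 methyl (E)-3-(4-hydroxy-3,5-dimethoxyphenyl)-2-[2-hydroxy-3-methoxy-5-(3-methoxy-3-oxopropyl)phenyl]prop-2-enoate, via isoaurone lactone 7 (not isolated)
Conditions: piperidine (10 mol %), AcOH (10 mol %), toluene, Dean–Stark reflux, 4 h; evaporate; MeOH, H2SO4 (5 mol %), reflux, 6 h; NaHCO3, then concentrate
Reagents that add atoms: methanol, CO
Why: Knoevenagel condensation at the doubly activated C3 methylene of the benzofuranone (pKa about 13) gives the arylidene lactone, and acid-catalysed transesterification in excess methanol then opens the strained aryl ester and levels any ethyl or free-acid side chain back to the methyl ester; hydroxycinnamates neither add methanol nor cyclise under these acidic conditions, so no racemic 10 forms, and the alkene geometry does not matter because step 4 erases it.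

Step 4
Reactants: 8 methyl (E)-3-(4-hydroxy-3,5-dimethoxyphenyl)-2-[2-hydroxy-3-methoxy-5-(3-methoxy-3-oxopropyl)phenyl]prop-2-enoate
Product: 10 methyl (2S,3S)-2-(4-hydroxy-3,5-dimethoxyphenyl)-7-methoxy-5-(3-methoxy-3-oxopropyl)-2,3-dihydro-1-benzofuran-3-carboxylate, via para-quinone methide 9 (not isolated)
Conditions: N-[3,5-bis(trifluoromethyl)phenyl]squaramide of the quinidine- or quinine-derived 9-epi-amine (10 mol %, the pseudo-enantiomer that leads to the 2S,3S series), MeOH (5 equiv, proton shuttle, keeps 8 from relactonising), toluene/CH2Cl2 4:1, 0.1 M, 40 °C, 48 h; AcOH quench, SiO2 plug, one recrystallisation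
Reagents that add atoms: none
Why: Proposed new method: a catalytic enantioselective, redox-neutral cycloisomerisation (net hydroaryloxylation of a cinnamate, formally 5-endo) rerouted through a para-quinone methide, a conversion not described, to my knowledge, for α-(2-hydroxyaryl)-4-hydroxycinnamates even in racemic form; the quinuclidine nitrogen, matched in pKa to the sinapate OH, ionises the 4-OH, and the resulting vinylogous ester enolate is reprotonated at C-alpha to give 9, whose C-alpha–H is so acidic that its enantiomers interconvert through 8; the squaramide then holds the quinone-methide carbonyl while the amine activates the ring A phenol, so the O1–C2 bond closes by a Baldwin-allowed 5-exo-trig oxa-1,6-addition on one face only (dynamic kinetic asymmetric transformation); C2 is set in this C–O bond formation, and C3 follows as trans because aryl and ester avoid each other in the closing envelope and any cis isomer epimerises at the acidic C3–H; rearomatisation and relief of the cis-stilbene strain of 8 drive the closure, and the phenol of 10 is estimated to be about three pKa units less acidic than that of 8, so the catalyst stays on the substrate and should not reopen the product before conversion is complete; the closest known reaction types are amine–squaramide catalysed 1,6-additions to para-quinone methides, organocatalytic oxa-Michael closures to flavanones and chromanones, and the uncatalysed racemic quinone-methide ring closure that ends the biomimetic dehydrodimerisation of ferulates.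

Step 5
Reactants: 10 methyl (2S,3S)-2-(4-hydroxy-3,5-dimethoxyphenyl)-7-methoxy-5-(3-methoxy-3-oxopropyl)-2,3-dihydro-1-benzofuran-3-carboxylate
Product: 11 4-[(2S,3R)-3-(hydroxymethyl)-5-(3-hydroxypropyl)-7-methoxy-2,3-dihydro-1-benzofuran-2-yl]-2,6-dimethoxyphenol (target)
Conditions: i-Bu2AlH (DIBAL-H, 7 equiv), THF/toluene, −78 to 0 °C; aq. KNaC4H4O6 (potassium sodium tartrate)
Reagents that add atoms: none
Why: Ester-to-alcohol reduction with a non-basic aluminium hydride: the phenol is capped in situ as its aluminium phenoxide, so neither enolisation at C3 nor quinone-methide ring opening competes at or below 0 °C, both stereocentres are untouched, and the C3 descriptor changes from S to R only because CH2OH ranks below C2 whereas CO2Me ranked above it.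

**Compound list**
1 | methyl 3-(4-hydroxy-3-methoxyphenyl)propanoate | COC(=O)CCc1ccc(O)c(OC)c1 | starting material
2 | ethyl glyoxylate | CCOC(=O)C=O | starting material
3 | ethyl 2-hydroxy-2-[2-hydroxy-3-methoxy-5-(3-methoxy-3-oxopropyl)phenyl]acetate (racemic) | CCOC(=O)C(O)c1cc(CCC(=O)OC)cc(OC)c1O | intermediate
4 | ethyl 2-[2-hydroxy-3-methoxy-5-(3-methoxy-3-oxopropyl)phenyl]acetate | CCOC(=O)Cc1cc(CCC(=O)OC)cc(OC)c1O | intermediate (not isolated)
5 | methyl 3-(7-methoxy-2-oxo-2,3-dihydro-1-benzofuran-5-yl)propanoate | COC(=O)CCc1cc(OC)c2OC(=O)Cc2c1 | intermediate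
6 | syringaldehyde | COc1cc(C=O)cc(OC)c1O | starting material
7 | methyl 3-[(3E)-3-(4-hydroxy-3,5-dimethoxybenzylidene)-7-methoxy-2-oxo-2,3-dihydro-1-benzofuran-5-yl]propanoate | COC(=O)CCc1cc(OC)c2OC(=O)/C(=C/c3cc(OC)c(O)c(OC)c3)c2c1 | intermediate (not isolated)
8 | methyl (E)-3-(4-hydroxy-3,5-dimethoxyphenyl)-2-[2-hydroxy-3-methoxy-5-(3-methoxy-3-oxopropyl)phenyl]prop-2-enoate | COC(=O)CCc1cc(OC)c(O)c(c1)/C(=C\c1cc(OC)c(O)c(OC)c1)C(=O)OC | intermediate
9 | methyl (2R)-3-(3,5-dimethoxy-4-oxocyclohexa-2,5-dien-1-ylidene)-2-[2-hydroxy-3-methoxy-5-(3-methoxy-3-oxopropyl)phenyl]propanoate (para-quinone methide; enantiomers interconvert through 8, productive R form drawn) | COC(=O)CCc1cc(OC)c(O)c(c1)[C@@H](C=C1C=C(OC)C(=O)C(OC)=C1)C(=O)OC | intermediate (not isolated)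
10 | methyl (2S,3S)-2-(4-hydroxy-3,5-dimethoxyphenyl)-7-methoxy-5-(3-methoxy-3-oxopropyl)-2,3-dihydro-1-benzofuran-3-carboxylate (trans) | COc1cc([C@H]2Oc3c(OC)cc(CCC(=O)OC)cc3[C@@H]2C(=O)OC)cc(OC)c1O | intermediate
11 | 4-[(2S,3R)-3-(hydroxymethyl)-5-(3-hydroxypropyl)-7-methoxy-2,3-dihydro-1-benzofuran-2-yl]-2,6-dimethoxyphenol (trans) | COc1cc([C@H]2Oc3c(OC)cc(CCCO)cc3[C@@H]2CO)cc(OC)c1O | target

**Total step count:** 5. **Longest linear sequence:** 5 (1 → 3 → 5 → 8 → 10 → 11).

**Three steps most likely to fail**

First, step 4, the proposed new step.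
- **Risk:** the tautomerisation of 8 to 9 is uphill, by roughly 15–18 kcal/mol on a rough estimate, so turnover may be slow. The equilibrium constant for closure is only estimated to be favourable. Reversible reopening could erode the ee.
- **Fallback, known chemistry only, from 8 back to 10:**
  - Saponify both esters with LiOH in THF/H2O to give (E)-2-[5-(2-carboxyethyl)-2-hydroxy-3-methoxyphenyl]-3-(4-hydroxy-3,5-dimethoxyphenyl)prop-2-enoic acid F1. Keep it as its triethylammonium salt so that it does not relactonise.
  - Hydrogenate with [Ir(cod)(SIPHOX)]BArF under H2 (6 bar) in MeOH with Et3N. SIPHOX is the spiro phosphine–oxazoline ligand, with the antipode chosen for the R acid, and BArF is tetrakis[3,5-bis(trifluoromethyl)phenyl]borate. This catalyst type is established for α-substituted cinnamic acids. The product is (2R)-2-[5-(2-carboxyethyl)-2-hydroxy-3-methoxyphenyl]-3-(4-hydroxy-3,5-dimethoxyphenyl)propanoic acid F2.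
  - Alkylate both carboxylates with MeI/KHCO3 in DMF, without acidification, to give methyl (2R)-3-(4-hydroxy-3,5-dimethoxyphenyl)-2-[2-hydroxy-3-methoxy-5-(3-methoxy-3-oxopropyl)phenyl]propanoate F3.
  - Oxidise the more electron-rich syringyl phenol with Ag2O in CH2Cl2. This gives 9 as a single enantiomer under neutral conditions. It closes spontaneously and trans-selectively to 10, as in the classical Ag2O dehydrodimerisation of ferulates.

Second, step 1.
- **Risk:** the guaiacol methoxy group and the ester may tie up TiCl4, and the electron-rich phenol may add twice to give a diarylacetate.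
- **Fallback, from 1 back to 5, replacing electrophilic substitution by cross-coupling:**
  - Iodinate the only free ortho position with NIS and catalytic TsOH in MeCN to give methyl 3-(4-hydroxy-3-iodo-5-methoxyphenyl)propanoate F4.
  - Couple it with the Reformatsky reagent BrZnCH2CO2t-Bu (2.5 equiv; the first equivalent forms the zinc phenoxide) under Pd(dba)2/P(t-Bu)3 in THF. This gives tert-butyl 2-[2-hydroxy-3-methoxy-5-(3-methoxy-3-oxopropyl)phenyl]acetate F5.
  - Treat with TFA in CH2Cl2, which cleaves the tert-butyl ester and closes the lactone to 5.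

Third, step 2.
- **Risk:** hydrogenolysis of a benzylic C–O bond next to a carbonyl group can be sluggish.
- **Fallback, from 3 back to 5, replacing hydrogenolysis by halide exchange and metal reduction:**
  - Lactonise 3 with TsOH in toluene to give methyl 3-(3-hydroxy-7-methoxy-2-oxo-2,3-dihydro-1-benzofuran-5-yl)propanoate F6.
  - Convert the hydroxyl group with SOCl2 and catalytic pyridine into methyl 3-(3-chloro-7-methoxy-2-oxo-2,3-dihydro-1-benzofuran-5-yl)propanoate F7.
  - Remove the α-chlorine with Zn dust in AcOH at rt to give 5.

**Further compounds**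
F1 | step 4 | (E)-2-[5-(2-carboxyethyl)-2-hydroxy-3-methoxyphenyl]-3-(4-hydroxy-3,5-dimethoxyphenyl)prop-2-enoic acid | OC(=O)CCc1cc(OC)c(O)c(c1)/C(=C\c1cc(OC)c(O)c(OC)c1)C(=O)O
F2 | step 4 | (2R)-2-[5-(2-carboxyethyl)-2-hydroxy-3-methoxyphenyl]-3-(4-hydroxy-3,5-dimethoxyphenyl)propanoic acid | OC(=O)CCc1cc(OC)c(O)c(c1)[C@@H](Cc1cc(OC)c(O)c(OC)c1)C(=O)O
F3 | step 4 | methyl (2R)-3-(4-hydroxy-3,5-dimethoxyphenyl)-2-[2-hydroxy-3-methoxy-5-(3-methoxy-3-oxopropyl)phenyl]propanoate | COC(=O)CCc1cc(OC)c(O)c(c1)[C@@H](Cc1cc(OC)c(O)c(OC)c1)C(=O)OC
F4 | step 1 | methyl 3-(4-hydroxy-3-iodo-5-methoxyphenyl)propanoate | COC(=O)CCc1cc(I)c(O)c(OC)c1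
F5 | step 1 | tert-butyl 2-[2-hydroxy-3-methoxy-5-(3-methoxy-3-oxopropyl)phenyl]acetate | CC(C)(C)OC(=O)Cc1cc(CCC(=O)OC)cc(OC)c1O
F6 | step 2 | methyl 3-(3-hydroxy-7-methoxy-2-oxo-2,3-dihydro-1-benzofuran-5-yl)propanoate (racemic) | COC(=O)CCc1cc(OC)c2OC(=O)C(O)c2c1
F7 | step 2 | methyl 3-(3-chloro-7-methoxy-2-oxo-2,3-dihydro-1-benzofuran-5-yl)propanoate (racemic) | COC(=O)CCc1cc(OC)c2OC(=O)C(Cl)c2c1
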